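**Retrosynthetic overview**

1. Labels: diquinane C1–C8 (ring A = cyclopentane C1–C5, with C1 the methyl-bearing fusion carbon, C2 the side-chain carbon, C5 the fusion CH; ring B = cyclopentene C1, C5–C8); hydroazulene C1′–C8a′ (ring C five-membered, ring D seven-membered, C4′ the ketone); side chain C1″–C5″.
2. Ring D is closed last by ring-closing metathesis (C8′=C8a′). Its C4′ ketone travels as a dithiane joined to ring C by trans-opening of an epoxide, which fixes C3a′ cis to C1′. The side chain comes from Felkin addition of the acetylide of (R)-but-3-yn-2-ol to the C2 methyl ketone and trans-reduction.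
3. The C7–C1′ bond comes from palladium-catalysed asymmetric allylic alkylation of the ring-B ketone enolate with a cyclopentenyl carbonate (ring C arrives intact). The C6=C7 alkene comes from enol-triflate reduction and allylic-diazene 1,3-transposition, which erase both temporary oxygens of ring B.
4. Ring A (key step) comes from a thiyl-radical-catalysed, strain-releasing [3+2] union of a 1-silyloxyvinyl cyclopropane with (R)-4-silyloxy-2-methylcyclopent-2-enone (ring B, from the commercial prostaglandin building block), forming C4–C5 and C1–C2. Ring order: B (bought), A, C (bought), D.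
5. Enabling feature: in ring A the ketone-level side-chain carbon sits on C2, next to the methyl-bearing quaternary fusion carbon C1 and two CH2 groups (C3, C4) away from the fusion CH C5. This is an acylcyclopropane C2–C3–C4 laid across the C1=C5 bond of an α-methyl cyclopentenone, whose carbonyl (C8) and γ-silyloxy group (C6) are temporary.

Key step: step 4

Remark: the C7 configuration of 10 is inconsequential (C7 becomes sp2 in step 7) and is left undefined; TBS = tert-butyldimethylsilyl.

**Route**

Step 1
Reactants: 1 (R)-4-[(tert-butyldimethylsilyl)oxy]cyclopent-2-en-1-one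
Product: 2 (R)-4-[(tert-butyldimethylsilyl)oxy]-2-iodocyclopent-2-en-1-one
Conditions: I2, pyridine, CH2Cl2, 0 °C → rt
Reagents that add atoms: iodine, II
Why: Pyridine-mediated α-iodination of an enone (Johnson iodination) is standard for 4-silyloxycyclopentenones and does not touch the C4 stereocentre.

Step 2
Reactants: 2 (R)-4-[(tert-butyldimethylsilyl)oxy]-2-iodocyclopent-2-en-1-one
Product: 3 (R)-4-[(tert-butyldimethylsilyl)oxy]-2-methylcyclopent-2-en-1-one
Conditions: SnMe4, PdCl2(PhCN)2 (5 mol%), AsPh3, CuI, NMP, 60 °C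
Reagents that add atoms: tetramethylstannane, C[Sn](C)(C)C
Why: Stille coupling of an α-iodoenone under neutral conditions, so the β-silyloxy ketone should not eliminate.

Step 3
Reactants: 4 cyclopropyl methyl ketone
Product: 5 tert-butyl[(1-cyclopropylethenyl)oxy]dimethylsilane
Conditions: TBSOTf, Et3N, CH2Cl2, 0 °C
Reagents that add atoms: tert-butyldimethylsilyl trifluoromethanesulfonate, CC(C)(C)[Si](C)(C)OS(=O)(=O)C(F)(F)F
Why: Soft enolisation of a methyl ketone with a silyl triflate and an amine gives the terminal silyl enol ether, the cyclopropyl C–H being far less acidic.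

Step 4
Reactants: 3 (R)-4-[(tert-butyldimethylsilyl)oxy]-2-methylcyclopent-2-en-1-one, 5 tert-butyl[(1-cyclopropylethenyl)oxy]dimethylsilane
Product: 6 cis-fused 6-(TBS-oxy)-1-methyl-2-[1-(TBS-oxy)ethenyl]bicyclo[3.3.0]octan-8-one (C2 substituent trans to the C1 methyl; C6 silyloxy cis to it)
Conditions: PhSSPh (20 mol%), AIBN (10 mol%), benzene, sunlamp, 40 °C; 5 (1.5 equiv)
Reagents that add atoms: none
Why: Proposed new method: phenylthiyl radical adds to the CH2 terminus of silyl enol ether 5, the α-silyloxy cyclopropylcarbinyl radical opens with release of ring strain to a primary homoallyl radical, this adds to the β-carbon of enone 3 (C5), and the electrophilic tertiary α-keto radical at C1 closes onto the electron-rich enol-ether carbon (C2) before β-scission expels PhS• and restores the silyl enol ether. The closest known reaction type is the thiyl-radical-catalysed vinylcyclopropane–alkene [3+2] cycloaddition (Feldman, Oshima), extended here to a 1-silyloxyvinyl cyclopropane and an α-methyl cyclic enone. Ring A is closed by a 5-exo-trig radical cyclisation, ring B being carried in with the enone. C5 is set by radical addition anti to the neighbouring silyloxy group, C1 follows because the three-atom tether can only close cis on the cyclopentanone, and C2 should come from the chair-like transition state that puts the enol ether under ring B (cis to C8). C2 also stays correctable, since it becomes the α-carbon of a methyl ketone in step 7, where the epimer trans to the angular methyl should be the stable one (as in 14β-pregnan-20-ones). The step needs the nucleophilic primary radical to attack C5 and not C1, and the α-keto radical to cyclise faster than it adds to a second enone; the enone polarisation and the matched electrophilic-radical/enol-ether pair should secure both.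

Step 5
Reactants: 7 cyclopent-2-en-1-ol (racemic)
Product: 8 cyclopent-2-en-1-yl methyl carbonate (racemic)
Conditions: ClCO2Me, pyridine, CH2Cl2, 0 °C
Reagents that add atoms: methyl chloroformate, COC(=O)Cl
Why: Acylation of a secondary allylic alcohol with a chloroformate.

Step 6
Reactants: 6 diquinane ketone, 8 cyclopent-2-en-1-yl methyl carbonate
Product: 10 ketone 6 carrying a cyclopent-2-en-1-yl group at C7 (C1′ as in the target), via lithium enolate 9 (not isolated)
Conditions: LiN(SiMe3)2, LiCl, THF, −78 °C; then 8, [Pd(C3H5)Cl]2 (2.5 mol%), Trost DACH-phenyl ligand (7.5 mol%), −78 → −40 °C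
Reagents that add atoms: none
Why: Palladium-catalysed asymmetric allylic alkylation of a preformed ketone enolate (Trost/Braun type): C7 is the only enolisable position, the chiral ligand (enantiomer chosen for the C1′ configuration shown) differentiates the two ends of the meso π-allyl complex, and the low temperature should keep the β-silyloxy enolate from eliminating.

Step 7
Reactants: 10 C7-cyclopentenyl ketone
Product: 12 2-acetyl-7-(cyclopent-2-en-1-yl)-6-hydroxy-1-methylbicyclo[3.3.0]oct-7-en-8-yl trifluoromethanesulfonate, via silylated enol triflate 11 (not isolated)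
Conditions: KN(SiMe3)2, PhNTf2, THF, −78 °C; then 48% aq HF, MeCN, 0 °C → rt
Reagents that add atoms: N-phenylbis(trifluoromethanesulfonimide), O=S(=O)(N(c1ccccc1)S(=O)(=O)C(F)(F)F)C(F)(F)F
Why: C7–H is the only α-hydrogen of the C8 ketone, so enolate trapping gives a single enol triflate, and aqueous HF then cleaves the silyl enol ether (to the methyl ketone) and the secondary silyl ether without touching the vinyl triflate.

Step 8
Reactants: 12 hydroxy enol triflate
Product: 13 epoxide of 12 (2,3-epoxycyclopentyl group, oxirane trans to the diquinane)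
Conditions: mCPBA, NaHCO3, CH2Cl2, 0 °C
Reagents that add atoms: 3-chloroperbenzoic acid, O=C(OO)c1cccc(Cl)c1
Why: Prilezhaev epoxidation: the electron-poor enol triflate is inert and the peracid should attack the cyclopentene anti to the bulky C1′ substituent.

Step 9
Reactants: 13 epoxy enol triflate
Product: 14 2-acetyl-7-(2,3-epoxycyclopentyl)-1-methylbicyclo[3.3.0]oct-7-en-6-ol
Conditions: Pd(OAc)2 (5 mol%), PPh3, HCO2H, n-Bu3N, DMF, 60 °C
Reagents that add atoms: none
Why: Palladium-catalysed formate reduction of an enol triflate (Cacchi reduction) exchanges OTf for H and leaves the alkene at C7=C8, with ketone, isolated epoxide and alcohol as spectators.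

Step 10
Reactants: 15 (R)-but-3-yn-2-ol
Product: 16 (R)-(but-3-yn-2-yloxy)(tert-butyl)dimethylsilane
Conditions: TBSCl, imidazole, DMF, rt
Reagents that add atoms: tert-butyldimethylsilyl chloride, CC(C)(C)[Si](C)(C)Cl
Why: Standard silylation of a secondary alcohol.

Step 11
Reactants: 14 epoxy methyl ketone, 16 silyl-protected butynol
Product: 18 tertiary propargylic alcohol (C1″ carbinol, alkyne C2″≡C3″, C4″ silyl ether), via lithium acetylide 17 (not isolated)
Conditions: 16 (3 equiv), n-BuLi, THF, −78 °C; then 14, −78 → −40 °C; aq NH4Cl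
Reagents that add atoms: none
Why: 1,2-Addition of a lithium acetylide to the methyl ketone under Felkin–Anh control by C2 (quaternary C1 anti to the nucleophile, the sense known from Grignard additions to 20-oxo steroids) should set C1″ as in the target; the isolated epoxide is inert at this temperature.

Step 12
Reactants: 18 propargylic alcohol with C6 allylic alcohol
Product: 21 epoxy enyne with the C6=C7 alkene and C8H2, via sulfonylhydrazine 19 (not isolated), via allylic diazene 20 (not isolated)
Conditions: 2-O2NC6H4SO2NHNH2, PPh3, DEAD, THF, −30 °C; then 23 °C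
Reagents that add atoms: none
Why: Myers reductive 1,3-transposition: Mitsunobu displacement at the secondary C6 carbinol (the tertiary alcohol cannot react), loss of sulfinic acid and retro-ene loss of N2 from the allylic diazene put hydrogen on C8 and the double bond at C6=C7.

Step 13
Reactants: 22 1,3-dithiane, 23 (S)-epichlorohydrin
Product: 26 (S)-2-(oxiran-2-ylmethyl)-1,3-dithiane, via 2-lithio-1,3-dithiane 24 (not isolated), via chlorohydrin alkoxide 25 (not isolated)
Conditions: n-BuLi, THF, −30 °C; then 23, −78 → 0 °C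
Reagents that add atoms: none
Why: The dithiane anion opens the epoxide at its CH2 and the alkoxide then displaces chloride, a known one-flask route to the dithianyl epoxide that keeps the stereocentre.

Step 14
Reactants: 26 (S)-2-(oxiran-2-ylmethyl)-1,3-dithiane
Product: 27 (R)-1-(1,3-dithian-2-yl)pent-4-en-2-ol
Conditions: CH2=CHMgBr, CuI (10 mol%), THF, −30 °C
Reagents that add atoms: vinylmagnesium bromide, C=C[Mg]Br
Why: Copper-catalysed Grignard opening of a terminal epoxide at its CH2 carbon.

Step 15
Reactants: 27 (R)-1-(1,3-dithian-2-yl)pent-4-en-2-ol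
Product: 28 (R)-tert-butyl{[1-(1,3-dithian-2-yl)pent-4-en-2-yl]oxy}dimethylsilane
Conditions: TBSCl, imidazole, DMF, rt
Reagents that add atoms: tert-butyldimethylsilyl chloride, CC(C)(C)[Si](C)(C)Cl
Why: Standard silylation of a secondary alcohol.

Step 16
Reactants: 21 epoxy enyne, 28 silyloxy pentenyl dithiane
Product: 30 trans-2-substituted cyclopentanol with the dithiane carbon (C4′) on C3a′ and the hydroxyl on C8a′, via lithiated dithiane 29 (not isolated)
Conditions: 28 (3 equiv), t-BuLi, THF/HMPA, −78 °C; then 21, −78 → −20 °C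
Reagents that add atoms: none
Why: Corey–Seebach opening of an epoxide by a 2-lithio-1,3-dithiane: SN2 attack at the less hindered oxirane carbon C3a′ with inversion brings the acyl-anion carbon in on the face of the C1′ substituent, so the C3a′–C4′ bond ends up cis to the C1′–C7 bond and the C8a′ hydroxyl trans to both (one equivalent of anion is spent on the tertiary hydroxyl).

Step 17
Reactants: 30 propargylic alcohol
Product: 31 (E)-allylic alcohol (C2″=C3″)
Conditions: NaAlH2(OCH2CH2OMe)2, THF, 0 °C → rt
Reagents that add atoms: none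
Why: Hydroxyl-directed trans-hydroalumination of the propargylic alcohol and protonolysis gives the (E)-alkene; no other group is reducible.

Step 18
Reactants: 31 secondary cyclopentanol
Product: 32 cyclopentanone (C8a′ ketone)
Conditions: Dess–Martin periodinane, NaHCO3, CH2Cl2, 0 °C
Reagents that add atoms: none
Why: Buffered, non-basic oxidation of the only free secondary alcohol (the tertiary allylic alcohol cannot be oxidised), which should leave the flanking centres C1′ and C3a′ unepimerised.

Step 19
Reactants: 32 cyclopentanone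
Product: 33 exocyclic methylene compound (C8a′=CH2)
Conditions: Cp2TiMe2, toluene, 65 °C
Reagents that add atoms: dimethyltitanocene, C[Ti+2]C.c1cc[cH-]c1.c1cc[cH-]c1
Why: Petasis methylenation is non-basic and works on hindered, enolisable ketones, so the methylene should go in without epimerisation or conjugation.

Step 20
Reactants: 33 methylene/terminal-alkene diene
Product: 34 hydroazulene with C4′ dithiane and two silyl ethers
Conditions: second-generation Hoveyda–Grubbs catalyst (10 mol%), toluene (2 mM), 80 °C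
Reagents that add atoms: none
Why: Ring-closing olefin metathesis between the exocyclic 1,1-disubstituted alkene and the terminal alkene closes ring D and gives the trisubstituted C8′=C8a′ alkene; the trisubstituted ring-B alkene and the hindered side-chain alkene are poor metathesis substrates.

Step 21
Reactants: 34 bis-silyl ether
Product: 35 triol with C4′ dithiane
Conditions: Bu4NF, THF, 0 °C → rt
Reagents that add atoms: none
Why: Fluoride cleaves both secondary silyl ethers while the ketone is still masked, so no β-silyloxy ketone is exposed to base.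

Step 22
Reactants: 35 triol dithiane
Product: 36 target compound CNP0358460.1
Conditions: MeI, CaCO3, MeCN/H2O (9:1), 45 °C
Reagents that add atoms: water, O
Why: Alkylative hydrolysis of the dithiane under buffered, neutral conditions unveils the C4′ ketone without base, which should preserve the β,γ-unsaturated ketone (C3a′) and the β-hydroxy ketone.

**Compound list**

1 | (R)-4-[(tert-butyldimethylsilyl)oxy]cyclopent-2-en-1-one | O=C1C=C[C@H](O[Si](C)(C)C(C)(C)C)C1 | starting material
2 | (R)-4-[(tert-butyldimethylsilyl)oxy]-2-iodocyclopent-2-en-1-one | O=C1C(I)=C[C@H](O[Si](C)(C)C(C)(C)C)C1 | intermediate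
3 | (R)-4-[(tert-butyldimethylsilyl)oxy]-2-methylcyclopent-2-en-1-one | CC1=C[C@H](O[Si](C)(C)C(C)(C)C)CC1=O | intermediate
4 | cyclopropyl methyl ketone | CC(=O)C1CC1 | starting material
5 | tert-butyl[(1-cyclopropylethenyl)oxy]dimethylsilane | C=C(O[Si](C)(C)C(C)(C)C)C1CC1 | intermediate
6 | cis-fused 6-(TBS-oxy)-1-methyl-2-[1-(TBS-oxy)ethenyl]bicyclo[3.3.0]octan-8-one | C=C(O[Si](C)(C)C(C)(C)C)[C@H]1CC[C@H]2[C@H](O[Si](C)(C)C(C)(C)C)CC(=O)[C@]21C | intermediate
7 | cyclopent-2-en-1-ol (racemic) | OC1C=CCC1 | starting material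
8 | cyclopent-2-en-1-yl methyl carbonate (racemic) | COC(=O)OC1C=CCC1 | intermediate
9 | lithium enolate of 6 (C7=C8–OLi) | C=C(O[Si](C)(C)C(C)(C)C)[C@H]1CC[C@H]2[C@H](O[Si](C)(C)C(C)(C)C)C=C(O[Li])[C@]21C | intermediate
10 | 6 with a cyclopent-2-en-1-yl group at C7 (C7 epimers) | C=C(O[Si](C)(C)C(C)(C)C)[C@H]1CC[C@H]2[C@H](O[Si](C)(C)C(C)(C)C)C([C@H]3CCC=C3)C(=O)[C@]21C | intermediate
11 | C7=C8 enol triflate of 10, both silyl groups in place | C=C(O[Si](C)(C)C(C)(C)C)[C@H]1CC[C@H]2[C@H](O[Si](C)(C)C(C)(C)C)C([C@H]3CCC=C3)=C(OS(=O)(=O)C(F)(F)F)[C@]21C | intermediate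
12 | 2-acetyl-7-(cyclopent-2-en-1-yl)-6-hydroxy-1-methylbicyclo[3.3.0]oct-7-en-8-yl triflate | CC(=O)[C@H]1CC[C@H]2[C@H](O)C([C@H]3CCC=C3)=C(OS(=O)(=O)C(F)(F)F)[C@]21C | intermediate
13 | epoxide of 12 (oxirane trans to the diquinane) | CC(=O)[C@H]1CC[C@H]2[C@H](O)C([C@H]3CC[C@@H]4O[C@H]34)=C(OS(=O)(=O)C(F)(F)F)[C@]21C | intermediate
14 | 2-acetyl-7-(2,3-epoxycyclopentyl)-1-methylbicyclo[3.3.0]oct-7-en-6-ol | CC(=O)[C@H]1CC[C@H]2[C@H](O)C([C@H]3CC[C@@H]4O[C@H]34)=C[C@]21C | intermediate
15 | (R)-but-3-yn-2-ol | C#C[C@@H](C)O | starting material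
16 | (R)-(but-3-yn-2-yloxy)(tert-butyl)dimethylsilane | C#C[C@@H](C)O[Si](C)(C)C(C)(C)C | intermediate
17 | lithium acetylide of 16 | [Li]C#C[C@@H](C)O[Si](C)(C)C(C)(C)C | intermediate
18 | tertiary propargylic alcohol with C6 allylic alcohol and epoxide | C[C@@H](O[Si](C)(C)C(C)(C)C)C#C[C@](C)(O)[C@H]1CC[C@H]2[C@H](O)C([C@H]3CC[C@@H]4O[C@H]34)=C[C@]21C | intermediate
19 | N-(C6-allyl)-N-(2-nitrobenzenesulfonyl)hydrazine (C6 inverted) | C[C@@H](O[Si](C)(C)C(C)(C)C)C#C[C@](C)(O)[C@H]1CC[C@H]2[C@@H](N(N)S(=O)(=O)c5ccccc5[N+](=O)[O-])C([C@H]3CC[C@@H]4O[C@H]34)=C[C@]21C | intermediate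
20 | C6 allylic diazene | C[C@@H](O[Si](C)(C)C(C)(C)C)C#C[C@](C)(O)[C@H]1CC[C@H]2[C@@H](N=N)C([C@H]3CC[C@@H]4O[C@H]34)=C[C@]21C | intermediate
21 | epoxy enyne with C6=C7 alkene | C[C@@H](O[Si](C)(C)C(C)(C)C)C#C[C@](C)(O)[C@H]1CC[C@H]2C=C([C@H]3CC[C@@H]4O[C@H]34)C[C@]21C | intermediate
22 | 1,3-dithiane | C1CSCSC1 | starting material
23 | (S)-epichlorohydrin | ClC[C@@H]1CO1 | starting material
24 | 2-lithio-1,3-dithiane | [Li]C1SCCCS1 | intermediate
25 | lithium (S)-1-chloro-3-(1,3-dithian-2-yl)propan-2-olate | ClC[C@@H](O[Li])CC1SCCCS1 | intermediate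
26 | (S)-2-(oxiran-2-ylmethyl)-1,3-dithiane | S1CCCSC1C[C@H]2CO2 | intermediate
27 | (R)-1-(1,3-dithian-2-yl)pent-4-en-2-ol | S1CCCSC1C[C@H](O)CC=C | intermediate
28 | (R)-tert-butyl{[1-(1,3-dithian-2-yl)pent-4-en-2-yl]oxy}dimethylsilane | S1CCCSC1C[C@H](O[Si](C)(C)C(C)(C)C)CC=C | intermediate
29 | 2-lithio derivative of 28 | [Li]C1(C[C@H](O[Si](C)(C)C(C)(C)C)CC=C)SCCCS1 | intermediate
30 | dithiane-opened cyclopentanol (C3a′–C4′ bond cis to C1′–C7, C8a′–OH trans) | C[C@@H](O[Si](C)(C)C(C)(C)C)C#C[C@](C)(O)[C@H]1CC[C@H]2C=C([C@H]3CC[C@@H](C4(SCCCS4)C[C@H](O[Si](C)(C)C(C)(C)C)CC=C)[C@@H]3O)C[C@]21C | intermediate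
31 | (E)-allylic alcohol from 30 | C[C@@H](O[Si](C)(C)C(C)(C)C)/C=C/[C@](C)(O)[C@H]1CC[C@H]2C=C([C@H]3CC[C@@H](C4(SCCCS4)C[C@H](O[Si](C)(C)C(C)(C)C)CC=C)[C@@H]3O)C[C@]21C | intermediate
32 | C8a′ cyclopentanone | C[C@@H](O[Si](C)(C)C(C)(C)C)/C=C/[C@](C)(O)[C@H]1CC[C@H]2C=C([C@H]3CC[C@@H](C4(SCCCS4)C[C@H](O[Si](C)(C)C(C)(C)C)CC=C)C3=O)C[C@]21C | intermediate
33 | C8a′ exocyclic methylene compound | C[C@@H](O[Si](C)(C)C(C)(C)C)/C=C/[C@](C)(O)[C@H]1CC[C@H]2C=C([C@H]3CC[C@@H](C4(SCCCS4)C[C@H](O[Si](C)(C)C(C)(C)C)CC=C)C3=C)C[C@]21C | intermediate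
34 | hydroazulene with C4′ dithiane, C6′ and C4″ silyl ethers | C[C@@H](O[Si](C)(C)C(C)(C)C)/C=C/[C@](C)(O)[C@H]1CC[C@H]2C=C([C@H]3CC[C@H]4C5(SCCCS5)C[C@H](O[Si](C)(C)C(C)(C)C)CC=C34)C[C@]21C | intermediate
35 | triol with C4′ dithiane | C[C@@H](O)/C=C/[C@](C)(O)[C@H]1CC[C@H]2C=C([C@H]3CC[C@H]4C5(SCCCS5)C[C@H](O)CC=C34)C[C@]21C | intermediate
36 | CNP0358460.1 | C[C@@H](O)/C=C/[C@](C)(O)[C@H]1CC[C@H]2C=C([C@H]3CC[C@H]4C(=O)C[C@H](O)CC=C34)C[C@]21C | target

**Totals and risks**

Total step count: 22. Longest linear sequence: 16 steps (1 → 36 through steps 1, 2, 4, 6–9, 11, 12, 16–22).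

Steps most likely to fail:

1. Step 4 (proposed new method). The radical chain may not propagate: the α-keto radical may add to a second enone before it cyclises, or thiyl release may be slow. The closure may also favour the wrong C2 epimer. Fallback from 3, back at 12: the documented Feldman cycloaddition of parent vinylcyclopropane with an electron-poor alkene (PhSSPh, AIBN, benzene, light) should give vinyl diquinane ketone F1. Its lithium enolate F2 is allylated with 8 as in step 6 to the C7-cyclopentenyl ketone F3. KN(SiMe3)2/PhNTf2 gives the silyl-protected enol triflate F4, and aqueous HF gives the hydroxy enol triflate F5. Tsuji–Wacker oxidation of the terminal vinyl group (PdCl2, CuCl, O2, DMF/H2O) then gives methyl ketone 12.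

2. Step 6. Silanolate may be lost from the β-silyloxy enolate, and facial discrimination at the allyl terminus may be poor if ligand and chiral enolate are mismatched. Fallback from 6, back at 10: KN(SiMe3)2/PhNTf2 gives the C7=C8 enol triflate F6. Palladium-catalysed C–O coupling (Pd2(dba)3, a biaryl dialkylphosphine, Cs2CO3, toluene) with (R)-cyclopent-2-en-1-ol gives the allyl vinyl ether F7. Heating (toluene, 130 °C) brings about the suprafacial [3,3] Claisen rearrangement, which forms the C7–C1′ bond on the face that carried the oxygen and regenerates the C8 ketone without any enolate, returning 10.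

3. Step 16. SN2 attack of the tertiary dithiane anion at a flanked secondary oxirane carbon may be slow, and deprotonation at the allylic C1′–H may isomerise the epoxide to an allylic alcohol. Fallback from 21, back at 30: the smaller parent anion 24 opens the epoxide (THF/HMPA) to the dithianyl cyclopentanol F8. TESCl/imidazole gives the triethylsilyl ether F9. Lithiation (t-BuLi, THF/HMPA) and opening of (R)-2-allyloxirane at its CH2 carbon gives the homoallylic alcohol F10. TBSOTf/2,6-lutidine gives the mixed bis-silyl ether F11, and selective cleavage of the triethylsilyl ether (PPTS, MeOH) returns 30.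

**Further compounds**

F1 | step 4 | 6-(TBS-oxy)-2-ethenyl-1-methylbicyclo[3.3.0]octan-8-one | C=C[C@H]1CC[C@H]2[C@H](O[Si](C)(C)C(C)(C)C)CC(=O)[C@]21C
F2 | step 4 | lithium enolate of F1 | C=C[C@H]1CC[C@H]2[C@H](O[Si](C)(C)C(C)(C)C)C=C(O[Li])[C@]21C
F3 | step 4 | F1 with a cyclopent-2-en-1-yl group at C7 | C=C[C@H]1CC[C@H]2[C@H](O[Si](C)(C)C(C)(C)C)C([C@H]3CCC=C3)C(=O)[C@]21C
F4 | step 4 | C7=C8 enol triflate of F3 | C=C[C@H]1CC[C@H]2[C@H](O[Si](C)(C)C(C)(C)C)C([C@H]3CCC=C3)=C(OS(=O)(=O)C(F)(F)F)[C@]21C
F5 | step 4 | desilylated enol triflate (C6 alcohol, C2 vinyl) | C=C[C@H]1CC[C@H]2[C@H](O)C([C@H]3CCC=C3)=C(OS(=O)(=O)C(F)(F)F)[C@]21C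
F6 | step 6 | C7=C8 enol triflate of 6 | C=C(O[Si](C)(C)C(C)(C)C)[C@H]1CC[C@H]2[C@H](O[Si](C)(C)C(C)(C)C)C=C(OS(=O)(=O)C(F)(F)F)[C@]21C
F7 | step 6 | (R)-cyclopent-2-en-1-yl enol ether of 6 | C=C(O[Si](C)(C)C(C)(C)C)[C@H]1CC[C@H]2[C@H](O[Si](C)(C)C(C)(C)C)C=C(O[C@H]3C=CCC3)[C@]21C
F8 | step 16 | cyclopentanol with 1,3-dithian-2-yl on C3a′ | C[C@@H](O[Si](C)(C)C(C)(C)C)C#C[C@](C)(O)[C@H]1CC[C@H]2C=C([C@H]3CC[C@@H](C4SCCCS4)[C@@H]3O)C[C@]21C
F9 | step 16 | triethylsilyl ether of F8 | C[C@@H](O[Si](C)(C)C(C)(C)C)C#C[C@](C)(O)[C@H]1CC[C@H]2C=C([C@H]3CC[C@@H](C4SCCCS4)[C@@H]3O[Si](CC)(CC)CC)C[C@]21C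
F10 | step 16 | homoallylic alcohol from F9 and (R)-2-allyloxirane | C[C@@H](O[Si](C)(C)C(C)(C)C)C#C[C@](C)(O)[C@H]1CC[C@H]2C=C([C@H]3CC[C@@H](C4(SCCCS4)C[C@H](O)CC=C)[C@@H]3O[Si](CC)(CC)CC)C[C@]21C
F11 | step 16 | TBS ether of F10 | C[C@@H](O[Si](C)(C)C(C)(C)C)C#C[C@](C)(O)[C@H]1CC[C@H]2C=C([C@H]3CC[C@@H](C4(SCCCS4)C[C@H](O[Si](C)(C)C(C)(C)C)CC=C)[C@@H]3O[Si](CC)(CC)CC)C[C@]21C
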